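## Analysis of the target

The target 34 is a C19 gibberellin-type keto acid (gibberellin numbering throughout): cyclohexanone ring A (C1–C5, C10), cyclopentane ring B (C5, C6, C8, C9, C10), and a bicyclo[3.2.1]octane made of ring C (C8, C9, C11–C14) and ring D (C8, C13–C16) with the exocyclic C16=C17 alkene, while a γ-lactone (C19, O) bridges C4 and C10. It has nine stereocentres (C1, C4, C5, C6, C8, C9, C10, C12, C13), among them the quaternary carbons C4 and C8 and the fully substituted carbinol carbon C10. With β defined as the face of ring B that carries H-5, the substituents C1 (on C10), C7 (on C6), C11 (on C9) and C15 (on C8) are β, whereas C4 (on C5), O-10, H-9 and C14 are α; both ring fusions are therefore trans, but O-10 is syn to H-9 and anti to H-5. The 1-hydroxyl is β and axial, opposite the lactone bridge, the C18 methyl is β, and the 12-hydroxyl is α, axial on ring C and anti to the C15–C16 bridge. The sensitive groups are the non-enolisable β-keto lactone (retro-Claisen cleavage by nucleophiles), the β-hydroxy ketone (retro-aldol, dehydration), the exocyclic alkene (acid-induced migration and skeletal shifts) and the free acid. The difficulty lies in the contiguous array C4–C5–C6–C8–C9–C10 around ring B, and in the syn relation of O-10 and H-9: any six-membered ring B homologue is a trans-syn-trans system whose ring B cannot be a chair, so this relation has to be built under kinetic control and cannot be left to equilibration. The strategy rests on C6 of ring B, a methine that holds the exocyclic carboxyl carbon C7 and is bonded to quaternary C8: this is the pattern left behind when a cyclohexanone with its carbonyl carbon (C7) between C6 and C8 pushes that carbon out of the ring.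

## Retrosynthetic reasoning

**34 ⇐ 33 ⇐ 32 ⇐ 31.** The 1β-hydroxyl sits β to the C3 ketone, so the C1–O bond is cut back through epoxy ketone 32 to the ring A enone 31; the silyl ether of 33 is removed last. The gain is that the retro-aldol-prone aldol unit does not exist before the last two steps, and that ring A of 31 has no enolisable position. Forward, oxygen must reach C1 from the β face (the α face is covered by the lactone bridge) and the C2–O bond must be cleaved reductively while C1–O stays.

**31 ⇐ 29 (through 30).** The C6–C8 bond is cut and C8 is joined to C7 instead, which turns ring B into a cyclohexanone carrying a diazo group at C6. This is the place to cut because quaternary C8 cannot be made by enolate chemistry inside a cyclopentane that already carries its neighbours, whereas in the homologue C8 is simply the blocked α-carbon of the C7 ketone. The gain is that ring B becomes accessible by annulation and that the C7 acid, the C6 centre and the ring size all come from one step. Forward, nitrogen must leave, C8 must shift with retention, the ketene 30 must be hydrated and C6 must be protonated on the α face.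

**29 ⇐ 27.** The diazo group is removed from C6. Ketone 27 has only this enolisable carbon, because C8 and C4 are quaternary and the ring A enone has no acidic hydrogen, so the diazo transfer needs no regiocontrol.

**27 ⇐ 24 ⇐ 23 ⇐ 21 + 22.** Ring A and the lactone are opened at C1=C2 (aldol condensation), at C4–C5 (conjugate addition) and at the ester bond O–C19. The cut is made here because an acyl chain hung on O-10 can reach C5 only on the α face, so the configuration at C5 follows from C10. The C4 centre is then decided by the requirement that the acetyl group and C1 lie on the same side of the lactone. All ring A carbons except C1 come from 22.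

**21 ⇐ 19 ⇐ 18 ⇐ 17.** The C10–O bond is cut back to the exocyclic enol ether 17. O-10 must be α, equatorial on a chair ring B and syn to H-9. A carbon nucleophile added to a C10 ketone, or an electrophile added axially to an endocyclic C10 dienol, would deliver the opposite arrangement. An exocyclic C10=C1 double bond has no axial preference and is oxidised from the open α side, because the β side is blocked by the syn-axial C15 methylene. The ring B enone of 21 then arises by oxidation of the C7 carbinol of 19.

**17 ⇐ 15 ⇐ 14 ⇐ 13 ⇐ 10 + 11.** The C10–C1 bond is cut: C1 is the carbon of 11, attached at the γ-position of enone 10 through its extended enol. This uses the only carbonyl that can activate C10 at that stage. The same enone is then used to set H-9 by dissolving-metal reduction (trans B/C fusion under ordinary chair control), and its ketone becomes the axial 12-carbinol by hydride addition from the bridge side.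

**10 ⇐ 9 ⇐ 8 ⇐ 7 ⇐ 6.** Ring D is opened at C13–C16: a propargyl group on C8 and the C12/C13 enol silane 9 close the bicyclo[3.2.1]octane and bring the exocyclic methylene with them. C13 cannot form with the wrong configuration, because the tether reaches only one face. The C7 carbonyl is carried as a silyl-protected carbinol (7, 8) so that only C13 can be enolised.

**6 ⇐ 3 + 4; 3 ⇐ 1 + 2.** Ring C is cut by a Robinson annulation: C8–C14 by Michael addition and C9=C11 by aldol condensation. The symmetric dione 3 allows an enantioselective aldol step, which fixes C8 and with it the absolute configuration of every later centre.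

## Alternatives that were turned down

**Alternative 1:** Here ring B is the starting ring. C9–C11 and C8–C14 are disconnected from the 4-silyloxy cyclopentenone A1, which already carries O-10 and the alkyne for ring D.

- Forward key step: an allylic organocopper nucleophile adds to C9 of A1 on the face away from the silyloxy group, and the enolate is hydroxymethylated at C8 away from the new chain. This gives A2 with quaternary C8 and the C8/C9 trans relation.
- For it: the step is convergent, sets C8 and C9 from one resolved carbinol, and ring B has its final size, so no ring contraction is needed.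
- Against it for this target:
  - C6 of A2 is a ketone without C7, so a one-carbon homologation to the acid with control of C6 is still owed.
  - O-10 is a secondary silyl ether that must become a fully substituted carbinol bearing C1, and addition to a C10 ketone has the wrong face open.
  - The enolate trapped at a fully substituted carbon next to a β-silyloxy ketone can equilibrate and expel the silyloxy group.
  - Rings C, D, A and the lactone all remain to be built after A2.
- Comparison: Alternative 1 is stronger on convergence and on the direct C8/C9 relation. The chosen strategy offers catalytic absolute control at C8 in its first ring-forming step, and a key step that delivers C7, C6 and the ring size when every other ring is already in place.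

**Alternative 2:** Ring A and the lactone are disconnected together at C4–C5 and C10–O from the cyclopentene A3, whose C10 carries the C1–C3 chain ending in an α-methyl β-keto ester.

- Forward key step: a one-electron oxidant based on trivalent manganese converts the keto ester into the C4 radical, which closes 6-endo on C5. The tertiary C10 radical is oxidised further, and the cation is captured by the ester carbonyl oxygen to give lactone A4.
- For it: one step makes ring A, quaternary C4, C5 and the lactone, and C4 cannot carry the wrong group into the lactone. On this point it is clearly shorter than steps 14–16 of the chosen route.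
- Against it for this target:
  - The 6-endo closure competes with 5-exo attack at C10.
  - The face of C5 that is attacked is controlled only by the remote C6 ester and the C8/C9 substituents.
  - A4 lacks the C1 oxygen and C17. Ring A would have to be desaturated in the presence of a second enolisable ketone at C16, and C16 methylenated in the presence of the C3 ketone.
  - A3, a ring B cyclopentene with its own stereocentres, still needs a synthesis.
- Comparison: Alternative 2 wins on step count for ring A. The chosen strategy offers a C1=C2 double bond that comes directly from the ring A closure, an exocyclic methylene in place from step 6, and ring B centres that come with the ring contraction.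

**Alternative 3:** Ring C is closed last at C12–C13. A6 is disconnected to A5, in which C9 carries a two-carbon aldehyde chain and ring D is a spiro cyclopentanone on C8, present as its C13=C16 enol silane.

- Forward key step: a Lewis acid activates the aldehyde and the enol silane attacks through an open transition state. This forms C12–C13, and with it the bicyclo[3.2.1]octane, the 12-carbinol and C13.
- For it: the C12 carbinol arises with the ring, so no ketone reduction with uncertain facial selectivity is needed. On this point it is stronger than step 9 of the chosen route. The lactone part can also be finished beforehand.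
- Against it for this target:
  - The enol silane must be formed towards C13 and not C15 in a cyclopentanone whose two α-methylenes differ only remotely, and the wrong regioisomer would build the bicycle with the opposite sense at C8.
  - The open transition state does not guarantee the axial 12-hydroxyl.
  - The Lewis acid meets a β-silyloxy ketone in ring A, which can eliminate.
  - The C16 ketone must later be methylenated beside the C3 ketone.
- Comparison: the chosen strategy fixes C8, C13 and the methylene unambiguously by closing a tethered alkyne on a catalytically set quaternary centre, and it keeps the aldol unit of ring A masked as an enone until the end.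

Key step: step 18

Remark: 2,2,5,6-tetramethyl-4H-1,3-dioxin-4-one (22) is taken as a purchasable acylketene precursor; if it is not stocked, it is one known step from tert-butyl 2-methylacetoacetate, acetone and Ac2O/H2SO4.

## Route

Step 1
Reactants: 1 cyclohexane-1,3-dione; 2 propargyl bromide
Product: 3 2-(prop-2-yn-1-yl)cyclohexane-1,3-dione
Conditions: KOH, H2O, 60 °C
Reagents that add atoms: none
Why: C-alkylation of the stabilised 1,3-dione enolate by the reactive propargylic halide; in water the enolate oxygens are hydrogen-bonded, which favours attack through carbon. No stereocentre is formed.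

Step 2
Reactants: 3 2-(prop-2-yn-1-yl)cyclohexane-1,3-dione; 4 methyl vinyl ketone
Product: 6 (R)-8a-(prop-2-yn-1-yl)-3,4,8,8a-tetrahydronaphthalene-1,6(2H,7H)-dione, via triketone 5 (not isolated)
Conditions: Et3N (1 mol %), neat, rt; then N-tosyl-(Sa)-binam-L-prolinamide (2 mol %), PhCO2H (cat.), rt
Reagents that add atoms: none
Why: Michael addition followed by an enamine-mediated intramolecular aldol condensation (Hajos–Parrish–Eder–Sauer–Wiechert reaction, overall a Robinson annulation). The L-prolinamide enamine selects between the two enantiotopic ring carbonyls in the sense known for the (S)-Wieland–Miescher ketone, which for the propargyl group is (R)-6 and fixes C8.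

Step 3
Reactants: 6 (R)-8a-(prop-2-yn-1-yl)-3,4,8,8a-tetrahydronaphthalene-1,6(2H,7H)-dione
Product: 7 (4aR,5S)-5-hydroxy-4a-(prop-2-yn-1-yl)-4,4a,5,6,7,8-hexahydronaphthalen-2(3H)-one
Conditions: NaBH4 (0.3 equiv), EtOH, −10 °C
Reagents that add atoms: none
Why: Chemoselective 1,2-reduction: the saturated C7 ketone is more electrophilic than the enone carbonyl. Hydride attacks anti to the angular propargyl group, so the 7-hydroxyl is β; this centre is removed again in step 13.

Step 4
Reactants: 7 (4aR,5S)-5-hydroxy-4a-(prop-2-yn-1-yl)-4,4a,5,6,7,8-hexahydronaphthalen-2(3H)-one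
Product: 8 (4aR,5S)-4a-(prop-2-yn-1-yl)-5-(triethylsilyloxy)-4,4a,5,6,7,8-hexahydronaphthalen-2(3H)-one
Conditions: TESCl, imidazole, DMF, 0 °C → rt
Reagents that add atoms: triethylsilyl chloride, CC[Si](Cl)(CC)CC
Why: Silylation masks the C7 oxygen as an ether that cannot enolise or add to the alkyne, and that can later be cleaved in the presence of a TBS ether.

Step 5
Reactants: 8 (4aR,5S)-4a-(prop-2-yn-1-yl)-5-(triethylsilyloxy)-4,4a,5,6,7,8-hexahydronaphthalen-2(3H)-one
Product: 9 cross-conjugated TBS dienol ether of 8 (C12–OTBS; C12=C13 and C9=C11)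
Conditions: LiN(SiMe3)2, THF, −78 °C; TBSOTf
Reagents that add atoms: tert-butyldimethylsilyl triflate, CC(C)(C)[Si](C)(C)OS(=O)(=O)C(F)(F)F
Why: Kinetic deprotonation of the enone at the α′ carbon C13 and O-silylation give the 2-silyloxy-1,3-diene. At −78 °C the bulky amide leaves the γ-hydrogens at C10 and the alkyne C–H alone.

Step 6
Reactants: 9 cross-conjugated TBS dienol ether of 8
Product: 10 tricyclic enone (ring B cyclohexane with 7β-OTES; ring C 9(11)-en-12-one; ring D with the C16=C17 methylene; C15 β on C8; C16 β on C13)
Conditions: Ph3PAuCl (5 mol %), AgBF4 (5 mol %), toluene/MeOH 10:1, rt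
Reagents that add atoms: none
Why: Gold-catalysed Conia-ene-type carbocyclisation: the enol silane carbon C13 attacks the π-activated alkyne 5-exo-dig, forming C13–C16, and protodeauration leaves the exocyclic C16=C17. C13 is fixed by the bridge, because C16 can only reach the face of ring C that carries C15.

Step 7
Reactants: 10 tricyclic enone; 11 trimethyl orthoformate
Product: 13 10β-(dimethoxymethyl) derivative of enone 10 (10α-H), via trimethylsilyl dienol ether 12 (not isolated)
Conditions: TMSOTf (1.4 equiv), i-Pr2NEt (1.2 equiv), CH2Cl2, −78 → −20 °C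
Reagents that add atoms: none
Why: Soft enolisation can only go towards C10, because C13 is a bridgehead, and the extended enol silane reacts with the dimethoxycarbenium ion at its γ-terminus (vinylogous Mukaiyama reaction), which restores the enone. Axial attack on the β face is expected, as in 3,5-dienol ethers with an angular substituent, but the C10 configuration is erased in step 10.

Step 8
Reactants: 13 10β-(dimethoxymethyl) derivative of enone 10
Product: 14 saturated 12-ketone (9α-H; trans B/C; 10β-dimethoxymethyl; 7β-OTES)
Conditions: Li, NH3(l), THF, t-BuOH (1 equiv), −78 °C; NH4Cl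
Reagents that add atoms: none
Why: Dissolving-metal reduction of the enone: the β-carbanion at C9 is protonated axially on ring C, anti to the axial C15 bridge, which gives the trans B/C fusion with 9α-H. The isolated methylene, the acetal and the silyl ether are inert.

Step 9
Reactants: 14 saturated 12-ketone
Product: 15 12α-alcohol of 14 (hydroxyl axial on ring C; anti to the C15–C16 bridge)
Conditions: Li[HB(s-Bu)3] (L-Selectride), THF, −78 °C; then NaOH, H2O2
Reagents that add atoms: none
Why: Ketone reduction by a bulky borohydride: it approaches C12 along the equatorial trajectory on the bridge side, avoiding the two syn-axial hydrogens at C9 and C14 on the α face, and so gives the axial 12α-alcohol.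

Step 10
Reactants: 15 12α-alcohol of 14
Product: 17 12α-TBS ether with exocyclic C10=C1H(OMe) enol ether (E/Z mixture; 7β-OTES), via 12-O-TBS acetal 16 (not isolated)
Conditions: TBSOTf (1.2 equiv), i-Pr2NEt (4 equiv), CH2Cl2, −78 °C; then TMSOTf (1.5 equiv), −20 °C → rt
Reagents that add atoms: tert-butyldimethylsilyl triflate, CC(C)(C)[Si](C)(C)OS(=O)(=O)C(F)(F)F
Why: O-silylation, then silyl triflate/amine-mediated loss of methanol from the dimethyl acetal through its oxocarbenium ion (acetal to enol ether conversion). The only β-hydrogen is H-10, so C10 becomes trigonal and exocyclic.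

Step 11
Reactants: 17 12α-TBS ether with exocyclic enol ether
Product: 18 10α-hydroxy-10β-(dimethoxymethyl) compound (12α-OTBS; 7β-OTES)
Conditions: mCPBA (1.05 equiv), MeOH, −20 °C
Reagents that add atoms: mCPBA, OOC(=O)c1cccc(Cl)c1; methanol, CO
Why: Epoxidation of the electron-rich enol ether, which reacts far faster than the 1,1-disubstituted C16=C17, and methanolysis of the epoxy ether to the α-hydroxy acetal. The peracid attacks the exocyclic double bond from the equatorial α side because the axial β side is blocked by the syn-axial C15 methylene on C8, so O-10 is α and C1 β.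

Step 12
Reactants: 18 10α-hydroxy-10β-(dimethoxymethyl) compound
Product: 19 7β,10α-diol (10β-dimethoxymethyl; 12α-OTBS)
Conditions: PPTS, MeOH, rt
Reagents that add atoms: none
Why: Acid-catalysed methanolysis removes the triethylsilyl ether much faster than the hindered secondary TBS ether. In methanol the dimethyl acetal only exchanges with itself.

Step 13
Reactants: 19 7β,10α-diol
Product: 21 10α-hydroxy-5-en-7-one (10β-dimethoxymethyl; 12α-OTBS), via 7-ketone 20 (not isolated)
Conditions: IBX (4 equiv), DMSO, 25 → 75 °C
Reagents that add atoms: none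
Why: IBX oxidises the secondary alcohol to the ketone and then dehydrogenates it through its enol to the enone. Only C6/C5 can be desaturated because C8 is quaternary; the tertiary alcohol, acetal and TBS ether do not react.

Step 14
Reactants: 21 10α-hydroxy-5-en-7-one; 22 2,2,5,6-tetramethyl-4H-1,3-dioxin-4-one
Product: 23 10α-O-(2-methyl-3-oxobutanoyl) ester of 21 (both C4 epimers)
Conditions: toluene, 110 °C
Reagents that add atoms: none
Why: Retro-[4+2] fragmentation of the dioxinone releases acetyl(methyl)ketene, which acylates the hindered tertiary alcohol without catalyst (acylketene trapping). C4 of the β-keto ester is configurationally labile at this stage.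

Step 15
Reactants: 23 10α-O-(2-methyl-3-oxobutanoyl) ester of 21
Product: 24 10β-formyl keto ester (aldehyde from the acetal of 23)
Conditions: TESOTf, 2,4,6-collidine, CH2Cl2, 0 °C; then H2O
Reagents that add atoms: water, O
Why: The silyl triflate ionises the dimethyl acetal and collidine captures the oxocarbenium ion as a pyridinium salt, which water hydrolyses to the aldehyde. These non-protic conditions spare the TBS ether, the exocyclic alkene and the β-keto ester.

Step 16
Reactants: 24 10β-formyl keto ester
Product: 27 B-homo enone lactone ketone (ring A 1-en-3-one; 19,10α-lactone; 4β-methyl; 5β-H; 9α-H; 7-ketone; 12α-OTBS; 16-methylene), via Michael lactone 25 (not isolated), via aldol adduct 26 (not isolated)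
Conditions: DBU, MeCN, rt → 50 °C
Reagents that add atoms: none
Why: Tandem intramolecular Michael addition and aldol condensation. The β-keto ester enolate adds 5-(enolexo)-exo-trig to C5 on the α face, to which it is tethered through O-10 (axial attack, cis-fused γ-lactone, 5β-H); the methyl ketone enolate C2 then condenses with the C1 aldehyde 6-(enolendo)-exo-trig and dehydrates. Only the C4 epimer with acetyl cis to C1 can close ring A, and reversible Michael addition feeds material to it.

Step 17
Reactants: 27 B-homo enone lactone ketone
Product: 29 6-diazo-7-ketone of 27, via 6-trifluoroacetyl ketone 28 (not isolated)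
Conditions: LiN(SiMe3)2, THF, −78 °C; CF3CO2CH2CF3; then MsN3, Et3N, MeCN/H2O, rt
Reagents that add atoms: methanesulfonyl azide, CS(=O)(=O)N=[N+]=[N-]
Why: Detrifluoroacetylative diazo transfer (Regitz type) to a ketone activated in situ as its α-trifluoroacetyl derivative. C6 is the only enolisable carbon; the kinetic enolate is acylated at −78 °C before it can expel C4 in a retro-Michael sense.

Step 18
Reactants: 29 6-diazo-7-ketone of 27
Product: 31 ring-contracted 7-acid (12-O-TBS 1,2-didehydro-1-deoxy target; C7 β on C6), via ketene 30 (not isolated)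
Conditions: hν (λ ≥ 300 nm, Pyrex), THF/H2O 5:1, 10 °C
Reagents that add atoms: water, O
Why: Irradiation of the cyclic α-diazo ketone 29, which is locked s-cis, expels N2 in concert with the 1,2-shift of C8 from C7 to C6, so no free ketocarbene is available for C–H insertion or for attack on C16=C17; the shift forms the C6–C8 bond and ketene 30. Ring B becomes five-membered by ring contraction (a 1,2-shift within the ring, not an end-to-end closure), and the migrating quaternary C8 keeps its configuration. The closest known reaction type is the photochemical Wolff ring contraction of cyclic 2-diazo ketones next to a quaternary carbon, as used for ring-contracted steroid acids. Water adds to 30 and the resulting ene-1,1-diol is protonated at C6, the only new stereocentre. Protonation is expected on the α face, anti to the pseudo-axial C15 methylene on the neighbouring C8, which places C7 β, cis to H-5 and trans to the C4–C5 bond, and avoids eclipsing of C7 with C4 and its methyl group. The regiochemistry of the shift needs no control because C8 is the only carbon on the carbonyl besides the diazo carbon. The step requires that the diazo ketone is excited in preference to the ring A enone; light of λ ≥ 300 nm is absorbed far more strongly by the diazo ketone, and the enone has no alkene within reach for cycloaddition. Neutral aqueous THF leaves the β-keto lactone, the silyl ether and the exocyclic alkene untouched.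

Step 19
Reactants: 31 ring-contracted 7-acid
Product: 32 1β,2β-epoxy ketone acid
Conditions: H2O2 (30 % aq), LiOH, THF/H2O, 0 °C; then aq HCl to pH 3
Reagents that add atoms: hydrogen peroxide, OO
Why: Weitz–Scheffer nucleophilic epoxidation of the enone. Hydroperoxide adds to C1 on the β face because the α face of ring A is covered by the axial lactone bridge, so the epoxide is 1β,2β; low temperature limits attack on the β-keto lactone.

Step 20
Reactants: 32 1β,2β-epoxy ketone acid
Product: 33 12-O-TBS target (1β-hydroxy-3-ketone)
Conditions: SmI2, THF/MeOH, −90 °C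
Reagents that add atoms: none
Why: Single-electron reduction of the α,β-epoxy ketone by divalent samarium cleaves the C2–O bond next to the ketyl and leaves C1–O untouched, so the β-hydroxy ketone keeps the 1β configuration. The low temperature and immediate protonation suppress retro-aldol cleavage and dehydration.

Step 21
Reactants: 33 12-O-TBS target
Product: 34 target CNP0259985.3
Conditions: HF·pyridine, pyridine/THF, 0 °C → rt
Reagents that add atoms: none
Why: Fluoride cleavage of the TBS ether under buffered, weakly acidic conditions that leave the β-hydroxy ketone, the β-keto lactone and the exocyclic alkene intact.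

## Compound list

1 | cyclohexane-1,3-dione | O=C1CCCC(=O)C1 | starting material
2 | 3-bromoprop-1-yne (propargyl bromide) | C#CCBr | starting material
3 | 2-(prop-2-yn-1-yl)cyclohexane-1,3-dione | C#CCC1C(=O)CCCC1=O | intermediate
4 | but-3-en-2-one (methyl vinyl ketone) | CC(=O)C=C | starting material
5 | 2-(3-oxobutyl)-2-(prop-2-yn-1-yl)cyclohexane-1,3-dione (triketone, not isolated) | CC(=O)CCC1(CC#C)C(=O)CCCC1=O | intermediate
6 | (R)-8a-(prop-2-yn-1-yl)-3,4,8,8a-tetrahydronaphthalene-1,6(2H,7H)-dione | C#CC[C@]12CCC(=O)C=C1CCCC2=O | intermediate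
7 | (4aR,5S)-5-hydroxy-4a-(prop-2-yn-1-yl)-4,4a,5,6,7,8-hexahydronaphthalen-2(3H)-one | C#CC[C@]12CCC(=O)C=C1CCC[C@@H]2O | intermediate
8 | (4aR,5S)-4a-(prop-2-yn-1-yl)-5-(triethylsilyloxy)-4,4a,5,6,7,8-hexahydronaphthalen-2(3H)-one | C#CC[C@]12CCC(=O)C=C1CCC[C@@H]2O[Si](CC)(CC)CC | intermediate
9 | tert-butyldimethyl{[(4aR,5S)-4a-(prop-2-yn-1-yl)-5-(triethylsilyloxy)-4,4a,5,6,7,8-hexahydronaphthalen-2-yl]oxy}silane (cross-conjugated dienol ether, C12=C13 and C9=C11) | C#CC[C@]12CC=C(O[Si](C)(C)C(C)(C)C)C=C1CCC[C@@H]2O[Si](CC)(CC)CC | intermediate
10 | tricyclic enone: 7β-triethylsilyloxy-16-methylene-B,C,D-tricyclic 9(11)-en-12-one (C15 β on C8, C16 β on C13) | C=C1C[C@]23C[C@H]1C(=O)C=C2CCC[C@@H]3O[Si](CC)(CC)CC | intermediate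
11 | trimethyl orthoformate | COC(OC)OC | starting material
12 | 12-trimethylsilyloxy-9(10),11-diene of 10 (extended dienol ether, not isolated) | C=C1C[C@]23C[C@H]1C(O[Si](C)(C)C)=CC2=CCC[C@@H]3O[Si](CC)(CC)CC | intermediate
13 | 10β-(dimethoxymethyl)-7β-triethylsilyloxy-16-methylene-B,C,D-tricyclic 9(11)-en-12-one (10α-H) | C=C1C[C@]23C[C@H]1C(=O)C=C2[C@H](C(OC)OC)CC[C@@H]3O[Si](CC)(CC)CC | intermediate
14 | 9α-H 12-ketone: 10β-(dimethoxymethyl)-7β-triethylsilyloxy-16-methylene-B,C,D-tricyclic 12-one (trans B/C) | C=C1C[C@]23C[C@H]1C(=O)C[C@@H]2[C@H](C(OC)OC)CC[C@@H]3O[Si](CC)(CC)CC | intermediate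
15 | 12α-alcohol of 14 (hydroxyl axial, anti to the C15–C16 bridge) | C=C1C[C@]23C[C@H]1[C@@H](O)C[C@@H]2[C@H](C(OC)OC)CC[C@@H]3O[Si](CC)(CC)CC | intermediate
16 | 12α-tert-butyldimethylsilyl ether of 15 (12-O-TBS acetal, not isolated) | C=C1C[C@]23C[C@H]1[C@@H](O[Si](C)(C)C(C)(C)C)C[C@@H]2[C@H](C(OC)OC)CC[C@@H]3O[Si](CC)(CC)CC | intermediate
17 | 10-(methoxymethylene) compound: 12α-OTBS, 7β-OTES, exocyclic C10=C1H(OMe), E/Z mixture | C=C1C[C@]23C[C@H]1[C@@H](O[Si](C)(C)C(C)(C)C)C[C@@H]2C(=COC)CC[C@@H]3O[Si](CC)(CC)CC | intermediate
18 | 10α-hydroxy-10β-(dimethoxymethyl) compound (12α-OTBS, 7β-OTES) | C=C1C[C@]23C[C@H]1[C@@H](O[Si](C)(C)C(C)(C)C)C[C@@H]2[C@](O)(C(OC)OC)CC[C@@H]3O[Si](CC)(CC)CC | intermediate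
19 | 7β,10α-diol (10β-dimethoxymethyl, 12α-OTBS) | C=C1C[C@]23C[C@H]1[C@@H](O[Si](C)(C)C(C)(C)C)C[C@@H]2[C@](O)(C(OC)OC)CC[C@@H]3O | intermediate
20 | 10α-hydroxy-7-ketone (10β-dimethoxymethyl, 12α-OTBS; not isolated) | C=C1C[C@]23C[C@H]1[C@@H](O[Si](C)(C)C(C)(C)C)C[C@@H]2[C@](O)(C(OC)OC)CCC3=O | intermediate
21 | 10α-hydroxy-5-en-7-one (10β-dimethoxymethyl, 12α-OTBS) | C=C1C[C@]23C[C@H]1[C@@H](O[Si](C)(C)C(C)(C)C)C[C@@H]2[C@](O)(C(OC)OC)C=CC3=O | intermediate
22 | 2,2,5,6-tetramethyl-4H-1,3-dioxin-4-one | CC1=C(C)C(=O)OC(C)(C)O1 | starting material
23 | 10α-O-(2-methyl-3-oxobutanoyl) ester of 21 (C4 epimers) | C=C1C[C@]23C[C@H]1[C@@H](O[Si](C)(C)C(C)(C)C)C[C@@H]2[C@](OC(=O)C(C)C(C)=O)(C(OC)OC)C=CC3=O | intermediate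
24 | 10β-formyl-10α-(2-methyl-3-oxobutanoyloxy)-5-en-7-one (12α-OTBS) | C=C1C[C@]23C[C@H]1[C@@H](O[Si](C)(C)C(C)(C)C)C[C@@H]2[C@](OC(=O)C(C)C(C)=O)(C=O)C=CC3=O | intermediate
25 | Michael lactone: 19,10α-lactone with 4-methyl, 4-acetyl (cis to C1), 5β-H, 10β-formyl, 7-ketone (not isolated) | C=C1C[C@]23C[C@H]1[C@@H](O[Si](C)(C)C(C)(C)C)C[C@@H]2[C@@]4(C=O)OC(=O)[C@](C)(C(C)=O)[C@H]4CC3=O | intermediate
26 | aldol adduct: 1-hydroxy-3,7-diketone lactone, C1 configuration open (not isolated) | C=C1C[C@]23C[C@H]1[C@@H](O[Si](C)(C)C(C)(C)C)C[C@@H]2[C@]12OC(=O)[C@](C)(C(=O)CC1O)[C@H]2CC3=O | intermediate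
27 | B-homo enone lactone ketone: 12α-OTBS, 3,7-dioxo, 1-ene, 16-methylene, 19,10α-lactone, 5β-H, 9α-H | C=C1C[C@]23C[C@H]1[C@@H](O[Si](C)(C)C(C)(C)C)C[C@@H]2[C@]12OC(=O)[C@](C)(C(=O)C=C1)[C@H]2CC3=O | intermediate
28 | 6-trifluoroacetyl derivative of 27 (not isolated) | C=C1C[C@]23C[C@H]1[C@@H](O[Si](C)(C)C(C)(C)C)C[C@@H]2[C@]12OC(=O)[C@](C)(C(=O)C=C1)[C@H]2C(C(=O)C(F)(F)F)C3=O | intermediate
29 | 6-diazo-7-ketone (B-homo diazo ketone, 12α-OTBS) | C=C1C[C@]23C[C@H]1[C@@H](O[Si](C)(C)C(C)(C)C)C[C@@H]2[C@]12OC(=O)[C@](C)(C(=O)C=C1)[C@H]2C(=[N+]=[N-])C3=O | intermediate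
30 | ring-contracted ketene at C6 (not isolated) | C=C1C[C@]23C[C@H]1[C@@H](O[Si](C)(C)C(C)(C)C)C[C@@H]2[C@]12OC(=O)[C@](C)(C(=O)C=C1)[C@H]2C3=C=O | intermediate
31 | 12-O-TBS 1,2-didehydro-1-deoxy target acid (C7 β on C6) | C=C1C[C@]23C[C@H]1[C@@H](O[Si](C)(C)C(C)(C)C)C[C@@H]2[C@]12OC(=O)[C@](C)(C(=O)C=C1)[C@H]2[C@@H]3C(=O)O | intermediate
32 | 1β,2β-epoxy-3-ketone acid (12α-OTBS) | C=C1C[C@]23C[C@H]1[C@@H](O[Si](C)(C)C(C)(C)C)C[C@@H]2[C@]12OC(=O)[C@](C)(C(=O)[C@H]4O[C@@H]14)[C@H]2[C@@H]3C(=O)O | intermediate
33 | 12-O-TBS target (1β-hydroxy-3-ketone acid) | C=C1C[C@]23C[C@H]1[C@@H](O[Si](C)(C)C(C)(C)C)C[C@@H]2[C@]12OC(=O)[C@](C)(C(=O)C[C@H]1O)[C@H]2[C@@H]3C(=O)O | intermediate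
34 | CNP0259985.3: 1β,12α-dihydroxy-3-oxo-16-methylene C19-gibberellin 7-acid 19,10α-lactone (5β-H, 6α-H, 9α-H, C15 β on C8) | C=C1C[C@]23C[C@H]1[C@@H](O)C[C@@H]2[C@]12OC(=O)[C@](C)(C(=O)C[C@H]1O)[C@H]2[C@@H]3C(=O)O | target

## Step count and least certain steps

Total step count: 21 steps. Longest linear sequence: 21 steps from 1; the route is fully linear, and 2, 4, 11 and 22 are purchased.

**Step 18 (key step).** The most likely failure is protonation of the ketene hydrate on the β face, which would give the 6-epimer; a second risk is light absorption by the ring A enone, which would open side reactions. Fallback: starting from 27, the trimethylsilyl enol ether (LiN(SiMe3)2, TMSCl) is brominated with NBS on the β face, away from the C4–C5 bond, to give the 6β-bromo ketone F1. LiOH in aqueous THF at 0 °C then triggers the quasi-Favorskii (semibenzilic) rearrangement. Hydroxide adds to C7 and C8 shifts to C6 with inversion, because C8 carries no hydrogen for the cyclopropanone path. The stereospecific shift gives acid 31, where the route is rejoined.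

**Step 16.** The Michael addition may place the acetyl group on the concave side of the lactone, and the retro-Michael equilibration that should correct this may be slow. The methyl ketone enolate may also add reversibly to the C7 ketone and stall the cascade before ring A closes. Fallback from 21, returning at 27:
- Acylation with methyl 2-methylmalonyl chloride (pyridine, DMAP) gives the malonate ester F2.
- Cs2CO3 closes the same 5-exo Michael lactone, now the 4-methyl-4-methoxycarbonyl lactone F3 (both C4 epimers).
- LiCl in wet DMSO at 130 °C removes the methoxycarbonyl group (Krapcho reaction) to give the 4-methyl lactone acetal F4, in which C4 is enolisable.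
- Acetal cleavage as in step 15 gives the aldehyde F5.
- Still–Gennari olefination gives the (Z)-enoate F6.
- LiN(i-Pr)2 (2.2 equiv, −78 °C) forms the ketone and lactone enolates, and the lactone enolate C4 acylates the enoate ester (Dieckmann-type closure). It can do so only on the face that the C1–C3 chain reaches, so C4 is set by the ring closure, and 27 is obtained.

**Step 11.** The peracid may attack the exocyclic enol ether from the axial β face and give the C10 epimer. Fallback from 15, returning at 21:
- TBSOTf/2,6-lutidine at −78 °C gives 16, which is isolated this time.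
- PPTS/MeOH gives the 7β-alcohol F7.
- IBX gives the 10α-H enone acetal F8.
- TBSOTf/Et3N gives the 7-silyloxy-5(10),6-diene F9.
- Singlet oxygen (O2, hν, tetraphenylporphyrin, −78 °C) adds across C7 and C10 in a [4+2] sense on the α face, the side away from the pseudo-axial C15 next to the diene terminus. Reduction of the endoperoxide with PPh3 releases the C7 ketone and the 10α-hydroxyl, which gives 21.

**Step 9.** Hydride may be delivered from the α face, anti to C16, which would give the equatorial 12β-alcohol. Fallback from 14, returning at 15: NaBH4 in MeOH is used on purpose to obtain the 12β-alcohol F10. Mitsunobu inversion (4-nitrobenzoic acid, PPh3, DIAD) gives the 12α-(4-nitrobenzoate) F11, and K2CO3/MeOH releases 15.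

**Step 7.** The carbenium ion may attack the α-carbon C11 instead of C10, or the product acetal may lose methanol to a conjugated enol ether. Fallback from 10, returning at 13: TBSOTf/Et3N gives the isolable TBS dienol ether F12. 1,3-Dithienium tetrafluoroborate (CH2Cl2, −78 °C) alkylates it at the γ-carbon to give the 10-(1,3-dithian-2-yl) enone F13, and PhI(OCOCF3)2 in MeOH exchanges the dithiane for the dimethyl acetal, which gives 13.

Further compounds

F1 | step 18 | 6β-bromo-7-ketone of 27 | C=C1C[C@]23C[C@H]1[C@@H](O[Si](C)(C)C(C)(C)C)C[C@@H]2[C@]12OC(=O)[C@](C)(C(=O)C=C1)[C@H]2[C@H](Br)C3=O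
F2 | step 16 | 10α-O-(3-methoxy-2-methyl-3-oxopropanoyl) ester of 21 | C=C1C[C@]23C[C@H]1[C@@H](O[Si](C)(C)C(C)(C)C)C[C@@H]2[C@](OC(=O)C(C)C(=O)OC)(C(OC)OC)C=CC3=O
F3 | step 16 | 4-methyl-4-methoxycarbonyl Michael lactone (10β-dimethoxymethyl, 5β-H, C4 epimers) | C=C1C[C@]23C[C@H]1[C@@H](O[Si](C)(C)C(C)(C)C)C[C@@H]2[C@@]4(C(OC)OC)OC(=O)C(C)(C(=O)OC)[C@H]4CC3=O
F4 | step 16 | 4-methyl lactone acetal (10β-dimethoxymethyl, 5β-H, C4 epimers) | C=C1C[C@]23C[C@H]1[C@@H](O[Si](C)(C)C(C)(C)C)C[C@@H]2[C@@]4(C(OC)OC)OC(=O)C(C)[C@H]4CC3=O
F5 | step 16 | 4-methyl lactone aldehyde (10β-formyl) | C=C1C[C@]23C[C@H]1[C@@H](O[Si](C)(C)C(C)(C)C)C[C@@H]2[C@@]4(C=O)OC(=O)C(C)[C@H]4CC3=O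
F6 | step 16 | (Z)-enoate: 10β-[(Z)-2-(methoxycarbonyl)ethenyl] 4-methyl lactone | C=C1C[C@]23C[C@H]1[C@@H](O[Si](C)(C)C(C)(C)C)C[C@@H]2[C@@]4(/C=C\C(=O)OC)OC(=O)C(C)[C@H]4CC3=O
F7 | step 11 | 7β-alcohol of 16 (10β-dimethoxymethyl, 10α-H, 12α-OTBS) | C=C1C[C@]23C[C@H]1[C@@H](O[Si](C)(C)C(C)(C)C)C[C@@H]2[C@H](C(OC)OC)CC[C@@H]3O
F8 | step 11 | 10α-H 5-en-7-one (10β-dimethoxymethyl, 12α-OTBS) | C=C1C[C@]23C[C@H]1[C@@H](O[Si](C)(C)C(C)(C)C)C[C@@H]2[C@H](C(OC)OC)C=CC3=O
F9 | step 11 | 7-(tert-butyldimethylsilyloxy)-5(10),6-diene (10-dimethoxymethyl, 12α-OTBS) | C=C1C[C@]23C[C@H]1[C@@H](O[Si](C)(C)C(C)(C)C)C[C@@H]2C(C(OC)OC)=CC=C3O[Si](C)(C)C(C)(C)C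
F10 | step 9 | 12β-alcohol (12-epimer of 15) | C=C1C[C@]23C[C@H]1[C@H](O)C[C@@H]2[C@H](C(OC)OC)CC[C@@H]3O[Si](CC)(CC)CC
F11 | step 9 | 12α-(4-nitrobenzoate) of 15 | C=C1C[C@]23C[C@H]1[C@@H](OC(=O)c1ccc(cc1)[N+](=O)[O-])C[C@@H]2[C@H](C(OC)OC)CC[C@@H]3O[Si](CC)(CC)CC
F12 | step 7 | 12-(tert-butyldimethylsilyloxy)-9(10),11-diene of 10 | C=C1C[C@]23C[C@H]1C(O[Si](C)(C)C(C)(C)C)=CC2=CCC[C@@H]3O[Si](CC)(CC)CC
F13 | step 7 | 10β-(1,3-dithian-2-yl) enone (10α-H, 7β-OTES) | C=C1C[C@]23C[C@H]1C(=O)C=C2[C@H](C4SCCCS4)CC[C@@H]3O[Si](CC)(CC)CC
A1 | alternative 1 | 4-(tert-butyldimethylsilyloxy)-2-[3-(trimethylsilyl)prop-2-yn-1-yl]cyclopent-2-en-1-one | O=C1C[C@H](O[Si](C)(C)C(C)(C)C)C=C1CC#C[Si](C)(C)C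
A2 | alternative 1 | ring B cyclopentanone with C9 methallyl, C8 hydroxymethyl and C8 silylpropargyl groups and the C10 silyl ether | O=C1C[C@H](O[Si](C)(C)C(C)(C)C)[C@@H](CC(C)=C)[C@@]1(CO)CC#C[Si](C)(C)C
A3 | alternative 2 | ring B cyclopentene (C5=C10) with the C1–C4 α-methyl β-keto ester chain on C10, 12-acetate, 16-ketone, C7 methyl ester | O=C1C[C@]23C[C@H]1[C@@H](OC(C)=O)C[C@@H]2C(CCC(=O)C(C)C(=O)OC)=C[C@@H]3C(=O)OC
A4 | alternative 2 | 1-deoxy-16-oxo-17-nor target, 12-O-acetate methyl ester | O=C1C[C@]23C[C@H]1[C@@H](OC(C)=O)C[C@@H]2[C@]12OC(=O)[C@](C)(C(=O)CC1)[C@H]2[C@@H]3C(=O)OC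
A5 | alternative 3 | seco ring C aldehyde with the spiro ring D C13=C16 trimethylsilyl enol ether, 1-O-TBS methyl ester | C[Si](C)(C)OC1=CC[C@@]2(C1)[C@H](CC=O)[C@]34OC(=O)[C@](C)(C(=O)C[C@H]3O[Si](C)(C)C(C)(C)C)[C@H]4[C@@H]2C(=O)OC
A6 | alternative 3 | 16-oxo-17-nor target, 1-O-TBS methyl ester | O=C1C[C@]23C[C@H]1[C@@H](O)C[C@@H]2[C@]12OC(=O)[C@](C)(C(=O)C[C@H]1O[Si](C)(C)C(C)(C)C)[C@H]2[C@@H]3C(=O)OC
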